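**Retrosynthetic overview**
- The 29-membered ansa ring is closed last by forming the N–C2(quinone) bond: a copper-catalysed aerobic dehydrogenative amidation of the quinone C–H by the C1 primary amide of the fully deprotected seco-quinone.
- The seco-quinone comes from a C6 alkyne chain and (2Z,4Z)-5-iodo-2-methylpenta-2,4-dienamide (hydrostannation/Stille at C5–C6), then one-pot oxidative unmasking of the quinone and desilylation.
- C6–C15 is grown linearly from a C15 enal: two catalytic asymmetric acetaldehyde Mukaiyama aldols (C15, C11), a Wittig reaction (C12=C13) and a Marshall anti-propargylation (C8/C9).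
- C16–C23: an aryllithium opens a Z-locked α-methyl-α,β-unsaturated δ-lactone to give the (21Z)-enone aryl ketone; the lactone comes from Roche ester by Roush (Z)-crotylboration (C18–C20 triad) and Still–Gennari olefination.
- Ring order: naphthalene ring B by Diels–Alder on benzoquinone (ring A kept as a 1,4-dimethoxyarene), temporary lactone ring, quinone ring A unmasked, macrolactam ring last.

Assumptions: the ansa chain is numbered C1 (amide carbonyl) to C23 (aryl ketone); both enantiomers of Roche ester and of but-3-yn-2-ol are taken as cheap chiral-pool materials.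
Abbreviations: Ar = 5,8-dimethoxy-2-[(4-methoxybenzyl)oxy]-3-methylnaphthalen-1-yl; TBS = tert-butyldimethylsilyl; TES = triethylsilyl; PMB = 4-methoxybenzyl.

**Aryl bromide (steps 1–4)**

Step 1
Reactants: 1 3-methylbut-3-en-2-one
Product: 2 tert-butyldimethyl[(3-methylbuta-1,3-dien-2-yl)oxy]silane
Conditions: TBSOTf, Et3N, Et2O, 0 °C
Reagents that add atoms: tert-butyldimethylsilyl trifluoromethanesulfonate, CC(C)(C)[Si](C)(C)OS(=O)(=O)C(F)(F)F
Why: Silyl enol ether formation on the only enolisable side of the ketone gives the 2-silyloxy diene.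

Step 2
Reactants: 2 silyloxy diene; 3 1,4-benzoquinone
Product: 5 tert-butyl[(5,8-dimethoxy-3-methyl-1,4-dihydronaphthalen-2-yl)oxy]dimethylsilane, via Diels–Alder adduct 4 (not isolated)
Conditions: PhMe, rt; then K2CO3, Me2SO4, acetone, reflux
Reagents that add atoms: dimethyl sulfate, COS(=O)(=O)OC
Why: Diels–Alder cycloaddition, then base-mediated double enolisation of the cis-enedione with O-methylation aromatises ring A as its dimethyl ether (the two ring-fusion stereocentres vanish; the silyl enol ether survives anhydrous carbonate).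

Step 3
Reactants: 5 dihydronaphthalene silyl enol ether
Product: 8 1-bromo-5,8-dimethoxy-3-methylnaphthalen-2-ol, via bromoketone 6 (not isolated), via naphthol 7 (not isolated)
Conditions: NBS (1.05 equiv), THF, −78 → 0 °C; 2,6-lutidine; then NBS (1.0 equiv), 0 °C
Reagents that add atoms: N-bromosuccinimide, O=C1CCC(=O)N1Br
Why: α-Bromination of the silyl enol ether, E2 loss of HBr towards the benzylic CH2 and tautomerisation aromatise ring B to the 2-naphthol, which then undergoes electrophilic aromatic bromination at its only free ortho (α) position.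

Step 4
Reactants: 8 bromonaphthol
Product: 9 1-bromo-5,8-dimethoxy-2-[(4-methoxybenzyl)oxy]-3-methylnaphthalene
Conditions: PMBCl, K2CO3, Bu4NI (cat.), DMF, rt
Reagents that add atoms: 4-methoxybenzyl chloride, COc1ccc(CCl)cc1
Why: Williamson ether synthesis; the PMB ether tolerates the aryllithium and is later removed by the same oxidant that unmasks the quinone.

**Z-locked lactone (steps 5–9)**

Step 5
Reactants: 10 methyl (S)-3-hydroxy-2-methylpropanoate
Product: 11 methyl (S)-3-[(tert-butyldimethylsilyl)oxy]-2-methylpropanoate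
Conditions: TBSCl, imidazole, CH2Cl2, rt
Reagents that add atoms: tert-butyldimethylsilyl chloride, CC(C)(C)[Si](C)(C)Cl
Why: Standard silylation of the primary alcohol; the stereocentre (future C20) is untouched.

Step 6
Reactants: 11 silyl ether ester
Product: 12 (S)-3-[(tert-butyldimethylsilyl)oxy]-2-methylpropanal
Conditions: i-Bu2AlH (1.05 equiv), CH2Cl2, −78 °C; Rochelle salt
Reagents that add atoms: none
Why: DIBAL partial reduction stops at the tetrahedral aluminium hemiacetal at −78 °C, giving the aldehyde without epimerisation.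

Step 7
Reactants: 12 aldehyde
Product: 14 (2S,3R,4S)-2,4-dimethylhex-5-ene-1,3-diol, via silyl ether 13 (not isolated)
Conditions: diisopropyl (S,S)-tartrate (Z)-crotylboronate, 4 Å MS, PhMe, −78 °C; then 1 M HCl, MeOH, rt
Reagents that add atoms: diisopropyl (4S,5S)-2-[(Z)-but-2-en-1-yl]-1,3,2-dioxaborolane-4,5-dicarboxylate, C/C=C\CB1O[C@H](C(=O)OC(C)C)[C@@H](C(=O)OC(C)C)O1
Why: Roush asymmetric crotylboration through a chair transition state: the Z-reagent gives the 18,19-syn relationship, and re-face attack by the (S,S)-reagent matches the intrinsic anti-Felkin preference to give 19,20-anti (C18 S, C19 R); acidic methanolysis cleaves the borate and the primary TBS ether.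

Step 8
Reactants: 14 diol
Product: 15 (2R,3R,4S)-3-hydroxy-2,4-dimethylhex-5-enal
Conditions: TEMPO (10 mol %), PhI(OAc)2, CH2Cl2, rt; used crude
Reagents that add atoms: none
Why: Oxoammonium (TEMPO) oxidation is selective for the primary over the secondary alcohol.

Step 9
Reactants: 15 hydroxy aldehyde
Product: 17 (5S,6R)-6-[(2S)-but-3-en-2-yl]-3,5-dimethyl-5,6-dihydro-2H-pyran-2-one, via hydroxy enoate 16 (not isolated)
Conditions: (CF3CH2O)2P(O)CH(Me)CO2Me, KN(SiMe3)2, 18-crown-6, THF, −78 °C; then camphorsulfonic acid (cat.), CH2Cl2, rt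
Reagents that add atoms: methyl 2-[bis(2,2,2-trifluoroethoxy)phosphoryl]propanoate, COC(=O)C(C)P(=O)(OCC(F)(F)F)OCC(F)(F)F
Why: Still–Gennari olefination gives the (Z)-α-methyl enoate (the phosphonate anion is too weak a base to deprotonate the free hydroxyl), which lactonises and so locks the C21=C22 geometry in a ring.

**Fragment union and chain growth (steps 10–15)**

Step 10
Reactants: 9 aryl bromide; 17 lactone
Product: 20 (2Z,4S,5R,6S)-1-Ar-2,4,6-trimethyl-5-[(triethylsilyl)oxy]octa-2,7-dien-1-one, via aryllithium 18 (not isolated), via lithium alkoxide 19 (not isolated)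
Conditions: n-BuLi, THF, −78 °C; 17 (1.1 equiv), −78 °C; then Et3SiCl, −78 → 0 °C
Reagents that add atoms: chlorotriethylsilane, CC[Si](Cl)(CC)CC
Why: Bromine–lithium exchange, then 1,2-addition of the aryllithium to the lactone carbonyl gives a lithium lactolate in equilibrium with the ring-opened keto alkoxide; silylation of the unhindered secondary alkoxide traps the open aryl ketone, with the 21Z geometry inherited from the ring.

Step 11
Reactants: 20 aryl enone with terminal vinyl group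
Product: 21 (2E,4S,5R,6S,7Z)-9-Ar-4,6,8-trimethyl-9-oxo-5-[(triethylsilyl)oxy]nona-2,7-dienal
Conditions: crotonaldehyde (5 equiv), second-generation Hoveyda–Grubbs catalyst (5 mol %), CH2Cl2, 40 °C
Reagents that add atoms: (E)-but-2-enal, C/C=C/C=O
Why: Olefin cross-metathesis of the monosubstituted alkene gives the (E)-enal (thermodynamic control); the trisubstituted enone is inert.

Step 12
Reactants: 21 C15 enal
Product: 23 (2E,5R,6E,8S,9R,10S,11Z)-13-Ar-2,8,10,12-tetramethyl-13-oxo-5,9-bis[(triethylsilyl)oxy]trideca-2,6,11-trienal, via silyloxy aldehyde 22 (not isolated)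
Conditions: CH2=CHOSiEt3 (1.5 equiv), chiral N-triflyl imidodiphosphorimidate Brønsted acid (IDPi, 1 mol %, the enantiomer that delivers re-face attack), PhMe, −60 °C; then Ph3P=C(Me)CHO, −60 → 80 °C
Reagents that add atoms: triethyl(vinyloxy)silane, C=CO[Si](CC)(CC)CC; 2-(triphenylphosphoranylidene)propanal, CC(C=O)=P(c1ccccc1)(c1ccccc1)c1ccccc1
Why: Catalytic asymmetric Mukaiyama aldol of the acetaldehyde enol silane (single aldolisation with silyl transfer) sets C15 (R) under catalyst control and gives the β-silyloxy aldehyde directly; the Wittig reaction with the stabilised ylide then forms the (12E)-trisubstituted enal.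

Step 13
Reactants: 23 C11 enal
Product: 24 (3R,4E,7R,8E,10S,11R,12S,13Z)-15-Ar-4,10,12,14-tetramethyl-15-oxo-3,7,11-tris[(triethylsilyl)oxy]pentadeca-4,8,13-trienal
Conditions: CH2=CHOSiEt3 (1.5 equiv), the same IDPi enantiomer (2 mol %), PhMe, −40 °C; used crude
Reagents that add atoms: triethyl(vinyloxy)silane, C=CO[Si](CC)(CC)CC
Why: A second catalyst-controlled Mukaiyama aldol (same facial sense, re) sets C11 (R) and delivers the C9 aldehyde with C11 already protected.

Step 14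
Reactants: 25 (R)-but-3-yn-2-ol
Product: 26 (R)-but-3-yn-2-yl methanesulfonate
Conditions: MsCl, Et3N, CH2Cl2, −78 → 0 °C
Reagents that add atoms: methanesulfonyl chloride, CS(=O)(=O)Cl
Why: Mesylation at oxygen with retention at carbon.

Step 15
Reactants: 24 C9 aldehyde; 26 propargylic mesylate
Product: 28 (2Z,4S,5R,6S,7E,9R,11E,13R,15R,16S)-1-Ar-15-hydroxy-2,4,6,12,16-pentamethyl-5,9,13-tris[(triethylsilyl)oxy]octadeca-2,7,11-trien-17-yn-1-one, via allenylzinc 27 (not isolated)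
Conditions: Pd(OAc)2 (5 mol %), PPh3 (5 mol %), Et2Zn (3 equiv), THF, −78 → −20 °C
Reagents that add atoms: none
Why: Marshall propargylation: anti SN2′ oxidative addition of zerovalent palladium, transmetalation to the (P)-allenylzinc and cyclic SE2′ addition give the anti homopropargylic alcohol under reagent control (C8 S, C9 R); the hindered aryl ketone does not compete.

**Dienamide (steps 16–18)**

Step 16
Reactants: 29 ethyl propiolate
Product: 30 ethyl (Z)-3-iodoprop-2-enoate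
Conditions: NaI, AcOH, 70 °C
Reagents that add atoms: sodium iodide, [Na+].[I-]
Why: Conjugate addition of iodide with anti protonation (hydroiodination) gives the (Z)-iodoacrylate.

Step 17
Reactants: 30 (Z)-iodoacrylate
Product: 32 methyl (2Z,4Z)-5-iodo-2-methylpenta-2,4-dienoate, via iodoacrolein 31 (not isolated)
Conditions: i-Bu2AlH, CH2Cl2, −78 °C, MeOH quench; cold solution added to (CF3CH2O)2P(O)CH(Me)CO2Me, KN(SiMe3)2, 18-crown-6, THF, −78 °C
Reagents that add atoms: methyl 2-[bis(2,2,2-trifluoroethoxy)phosphoryl]propanoate, COC(=O)C(C)P(=O)(OCC(F)(F)F)OCC(F)(F)F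
Why: DIBAL partial reduction gives the labile (Z)-3-iodoacrolein, which is trapped cold by Still–Gennari olefination to give the 2Z olefin while keeping 4Z.

Step 18
Reactants: 32 iododienoate
Product: 33 (2Z,4Z)-5-iodo-2-methylpenta-2,4-dienamide
Conditions: Me3Al, NH4Cl, PhMe, 0 → 50 °C
Reagents that add atoms: ammonium chloride, [NH4+].[Cl-]
Why: Weinreb aminolysis with the aluminium amide made in situ converts the ester to the primary amide without base-mediated isomerisation or conjugate addition.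

**Endgame (steps 19–21)**

Step 19
Reactants: 28 alkyne; 33 iododienamide
Product: 35 (2Z,4Z,6E,8S,9R,11R,12E,15R,16E,18S,19R,20S,21Z)-23-Ar-9-hydroxy-2,8,12,18,20,22-hexamethyl-23-oxo-11,15,19-tris[(triethylsilyl)oxy]tricosa-2,4,6,12,16,21-hexaenamide, via vinylstannane 34 (not isolated)
Conditions: Bu3SnH (1.05 equiv), Pd(PPh3)2Cl2 (3 mol %), THF, 0 °C; then 33, Cu(O2C-2-thienyl) (CuTC, 1.5 equiv), NMP, 0 °C → rt
Reagents that add atoms: none
Why: Palladium-catalysed syn-hydrostannation of the α-branched terminal alkyne gives the (E)-β-vinylstannane, and the Stille–Liebeskind coupling joins C5–C6 with retention of all olefin geometries under neutral conditions.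

Step 20
Reactants: 35 protected seco-amide
Product: 37 (2Z,4Z,6E,8S,9R,11R,12E,15R,16E,18S,19R,20S,21Z)-9,11,15,19-tetrahydroxy-23-(2-hydroxy-3-methyl-5,8-dioxo-5,8-dihydronaphthalen-1-yl)-2,8,12,18,20,22-hexamethyl-23-oxotricosa-2,4,6,12,16,21-hexaenamide, via silylated quinone 36 (not isolated)
Conditions: (NH4)2Ce(NO3)6 (5 equiv), MeCN/H2O 4:1, 0 °C; then 48 % aq. HF, 0 °C → rt
Reagents that add atoms: water, O
Why: Oxidative demethylation of the 1,4-dimethoxynaphthalene to the quinone with concurrent oxidative cleavage of the aryl PMB ether, then fluoride-mediated desilylation in the same aqueous acetonitrile.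

Step 21
Reactants: 37 seco-quinone primary amide
Product: 39 CNP0303373.2, via amidohydroquinone 38 (not isolated)
Conditions: Cu(OAc)2 (20 mol %), 1,10-phenanthroline (20 mol %), O2 (1 atm), MeCN/PhMe 1:1 (1 mM), 40 °C
Reagents that add atoms: none
Why: Proposed new method: acetate-assisted deprotonation gives a divalent copper amidate of the C1 primary amide, which adds in aza-Michael fashion to quinone C2 (the carbon β to the more electrophilic C4 carbonyl, since the C1 carbonyl is deactivated as a vinylogous acid by the para 6-hydroxyl); tautomerisation gives the 2-amidohydroquinone, and its aerobic re-oxidation by divalent copper/O2 makes the ring closure irreversible and forms the N–C2 bond and the 29-membered ring at high dilution. The closest known reaction type is the Cu(OAc)2-catalysed aerobic oxidative amination of 1,4-naphthoquinones with amines (and Chan–Lam/Goldberg amide N-arylation), not yet shown for a carboxamide N–H or for ring closure.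

**Compound list**

1 | 3-methylbut-3-en-2-one | CC(=O)C(C)=C | starting material
2 | tert-butyldimethyl[(3-methylbuta-1,3-dien-2-yl)oxy]silane | C=C(C)C(=C)O[Si](C)(C)C(C)(C)C | intermediate
3 | 1,4-benzoquinone | O=C1C=CC(=O)C=C1 | starting material
4 | cis-6-[(tert-butyldimethylsilyl)oxy]-7-methyl-4a,5,8,8a-tetrahydronaphthalene-1,4-dione (racemic, cis ring fusion) | O=C1C=CC(=O)[C@@H]2CC(O[Si](C)(C)C(C)(C)C)=C(C)C[C@H]12 | intermediate (not isolated)
5 | tert-butyl[(5,8-dimethoxy-3-methyl-1,4-dihydronaphthalen-2-yl)oxy]dimethylsilane | COc1ccc(OC)c2c1CC(O[Si](C)(C)C(C)(C)C)=C(C)C2 | intermediate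
6 | 3-bromo-5,8-dimethoxy-3-methyl-3,4-dihydronaphthalen-2(1H)-one (racemic) | COc1ccc(OC)c2c1CC(=O)C(C)(Br)C2 | intermediate (not isolated)
7 | 5,8-dimethoxy-3-methylnaphthalen-2-ol | COc1ccc(OC)c2cc(O)c(C)cc12 | intermediate (not isolated)
8 | 1-bromo-5,8-dimethoxy-3-methylnaphthalen-2-ol | COc1ccc(OC)c2c(Br)c(O)c(C)cc12 | intermediate
9 | 1-bromo-5,8-dimethoxy-2-[(4-methoxybenzyl)oxy]-3-methylnaphthalene | COc1ccc(COc2c(Br)c3c(OC)ccc(OC)c3cc2C)cc1 | intermediate
10 | methyl (S)-3-hydroxy-2-methylpropanoate | COC(=O)[C@@H](C)CO | starting material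
11 | methyl (S)-3-[(tert-butyldimethylsilyl)oxy]-2-methylpropanoate | COC(=O)[C@@H](C)CO[Si](C)(C)C(C)(C)C | intermediate
12 | (S)-3-[(tert-butyldimethylsilyl)oxy]-2-methylpropanal | O=C[C@@H](C)CO[Si](C)(C)C(C)(C)C | intermediate
13 | (2S,3R,4S)-1-[(tert-butyldimethylsilyl)oxy]-2,4-dimethylhex-5-en-3-ol | C=C[C@H](C)[C@@H](O)[C@@H](C)CO[Si](C)(C)C(C)(C)C | intermediate (not isolated)
14 | (2S,3R,4S)-2,4-dimethylhex-5-ene-1,3-diol | C=C[C@H](C)[C@@H](O)[C@@H](C)CO | intermediate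
15 | (2R,3R,4S)-3-hydroxy-2,4-dimethylhex-5-enal | C=C[C@H](C)[C@@H](O)[C@@H](C)C=O | intermediate
16 | methyl (2Z,4S,5R,6S)-5-hydroxy-2,4,6-trimethylocta-2,7-dienoate | C=C[C@H](C)[C@@H](O)[C@@H](C)/C=C(/C)C(=O)OC | intermediate (not isolated)
17 | (5S,6R)-6-[(2S)-but-3-en-2-yl]-3,5-dimethyl-5,6-dihydro-2H-pyran-2-one | C=C[C@H](C)[C@H]1OC(=O)C(C)=C[C@@H]1C | intermediate
18 | {5,8-dimethoxy-2-[(4-methoxybenzyl)oxy]-3-methylnaphthalen-1-yl}lithium | [Li]c1c(OCc2ccc(OC)cc2)c(C)cc2c(OC)ccc(OC)c12 | intermediate (not isolated)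
19 | lithium (3S,4R,5S,6Z)-8-Ar-3,5,7-trimethyl-8-oxoocta-1,6-dien-4-olate (in equilibrium with the cyclic lactolate) | C=C[C@H](C)[C@@H]([O-])[C@@H](C)/C=C(/C)C(=O)c1c(OCc2ccc(OC)cc2)c(C)cc2c(OC)ccc(OC)c12.[Li+] | intermediate (not isolated)
20 | (2Z,4S,5R,6S)-1-Ar-2,4,6-trimethyl-5-[(triethylsilyl)oxy]octa-2,7-dien-1-one | C=C[C@H](C)[C@@H](O[Si](CC)(CC)CC)[C@@H](C)/C=C(/C)C(=O)c1c(OCc2ccc(OC)cc2)c(C)cc2c(OC)ccc(OC)c12 | intermediate
21 | (2E,4S,5R,6S,7Z)-9-Ar-4,6,8-trimethyl-9-oxo-5-[(triethylsilyl)oxy]nona-2,7-dienal | O=C/C=C/[C@H](C)[C@@H](O[Si](CC)(CC)CC)[C@@H](C)/C=C(/C)C(=O)c1c(OCc2ccc(OC)cc2)c(C)cc2c(OC)ccc(OC)c12 | intermediate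
22 | (3R,4E,6S,7R,8S,9Z)-11-Ar-6,8,10-trimethyl-11-oxo-3,7-bis[(triethylsilyl)oxy]undeca-4,9-dienal | O=CC[C@@H](O[Si](CC)(CC)CC)/C=C/[C@H](C)[C@@H](O[Si](CC)(CC)CC)[C@@H](C)/C=C(/C)C(=O)c1c(OCc2ccc(OC)cc2)c(C)cc2c(OC)ccc(OC)c12 | intermediate (not isolated)
23 | (2E,5R,6E,8S,9R,10S,11Z)-13-Ar-2,8,10,12-tetramethyl-13-oxo-5,9-bis[(triethylsilyl)oxy]trideca-2,6,11-trienal | O=C/C(C)=C/C[C@@H](O[Si](CC)(CC)CC)/C=C/[C@H](C)[C@@H](O[Si](CC)(CC)CC)[C@@H](C)/C=C(/C)C(=O)c1c(OCc2ccc(OC)cc2)c(C)cc2c(OC)ccc(OC)c12 | intermediate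
24 | (3R,4E,7R,8E,10S,11R,12S,13Z)-15-Ar-4,10,12,14-tetramethyl-15-oxo-3,7,11-tris[(triethylsilyl)oxy]pentadeca-4,8,13-trienal | O=CC[C@@H](O[Si](CC)(CC)CC)/C(C)=C/C[C@@H](O[Si](CC)(CC)CC)/C=C/[C@H](C)[C@@H](O[Si](CC)(CC)CC)[C@@H](C)/C=C(/C)C(=O)c1c(OCc2ccc(OC)cc2)c(C)cc2c(OC)ccc(OC)c12 | intermediate
25 | (R)-but-3-yn-2-ol | C#C[C@@H](C)O | starting material
26 | (R)-but-3-yn-2-yl methanesulfonate | C#C[C@@H](C)OS(C)(=O)=O | intermediate
27 | (P)-buta-1,2-dien-1-yl(ethyl)zinc | [H]C(C)=[C@]=C([H])[Zn]CC | intermediate (not isolated)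
28 | (2Z,4S,5R,6S,7E,9R,11E,13R,15R,16S)-1-Ar-15-hydroxy-2,4,6,12,16-pentamethyl-5,9,13-tris[(triethylsilyl)oxy]octadeca-2,7,11-trien-17-yn-1-one | C#C[C@H](C)[C@H](O)C[C@@H](O[Si](CC)(CC)CC)/C(C)=C/C[C@@H](O[Si](CC)(CC)CC)/C=C/[C@H](C)[C@@H](O[Si](CC)(CC)CC)[C@@H](C)/C=C(/C)C(=O)c1c(OCc2ccc(OC)cc2)c(C)cc2c(OC)ccc(OC)c12 | intermediate
29 | ethyl propiolate | CCOC(=O)C#C | starting material
30 | ethyl (Z)-3-iodoprop-2-enoate | CCOC(=O)/C=C\I | intermediate
31 | (Z)-3-iodoprop-2-enal | O=C/C=C\I | intermediate (not isolated)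
32 | methyl (2Z,4Z)-5-iodo-2-methylpenta-2,4-dienoate | C/C(C(=O)OC)=C/C=C\I | intermediate
33 | (2Z,4Z)-5-iodo-2-methylpenta-2,4-dienamide | C/C(C(N)=O)=C/C=C\I | intermediate
34 | (E)-C6 tributylvinylstannane of 28 (alkyne replaced by (E)-CH=CH–SnBu3) | CCCC[Sn](CCCC)(CCCC)/C=C/[C@H](C)[C@H](O)C[C@@H](O[Si](CC)(CC)CC)/C(C)=C/C[C@@H](O[Si](CC)(CC)CC)/C=C/[C@H](C)[C@@H](O[Si](CC)(CC)CC)[C@@H](C)/C=C(/C)C(=O)c1c(OCc2ccc(OC)cc2)c(C)cc2c(OC)ccc(OC)c12 | intermediate (not isolated)
35 | (2Z,4Z,6E,8S,9R,11R,12E,15R,16E,18S,19R,20S,21Z)-23-Ar-9-hydroxy-2,8,12,18,20,22-hexamethyl-23-oxo-11,15,19-tris[(triethylsilyl)oxy]tricosa-2,4,6,12,16,21-hexaenamide | C/C(C(N)=O)=C/C=C\C=C\[C@H](C)[C@H](O)C[C@@H](O[Si](CC)(CC)CC)/C(C)=C/C[C@@H](O[Si](CC)(CC)CC)/C=C/[C@H](C)[C@@H](O[Si](CC)(CC)CC)[C@@H](C)/C=C(/C)C(=O)c1c(OCc2ccc(OC)cc2)c(C)cc2c(OC)ccc(OC)c12 | intermediate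
36 | 11,15,19-tris(triethylsilyl) ether of 37 (same configuration; aryl = 2-hydroxy-3-methyl-5,8-dioxo-5,8-dihydronaphthalen-1-yl) | C/C(C(N)=O)=C/C=C\C=C\[C@H](C)[C@H](O)C[C@@H](O[Si](CC)(CC)CC)/C(C)=C/C[C@@H](O[Si](CC)(CC)CC)/C=C/[C@H](C)[C@@H](O[Si](CC)(CC)CC)[C@@H](C)/C=C(/C)C(=O)c1c(O)c(C)cc2c1C(=O)C=CC2=O | intermediate (not isolated)
37 | (2Z,4Z,6E,8S,9R,11R,12E,15R,16E,18S,19R,20S,21Z)-9,11,15,19-tetrahydroxy-23-(2-hydroxy-3-methyl-5,8-dioxo-5,8-dihydronaphthalen-1-yl)-2,8,12,18,20,22-hexamethyl-23-oxotricosa-2,4,6,12,16,21-hexaenamide | C/C(C(N)=O)=C/C=C\C=C\[C@H](C)[C@H](O)C[C@@H](O)/C(C)=C/C[C@@H](O)/C=C/[C@H](C)[C@@H](O)[C@@H](C)/C=C(/C)C(=O)c1c(O)c(C)cc2c1C(=O)C=CC2=O | intermediate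
38 | hydroquinone form of 39 (macrocyclic 2-amido-1,4-dihydroxynaphthalene, same configuration) | C/C1=C/C=C\C=C\[C@H](C)[C@H](O)C[C@@H](O)/C(C)=C/C[C@@H](O)/C=C/[C@H](C)[C@@H](O)[C@@H](C)/C=C(/C)C(=O)c2c(O)c(C)cc3c(O)c(NC1=O)cc(O)c23 | intermediate (not isolated)
39 | CNP0303373.2: (2Z,4Z,6E,8S,9R,11R,12E,15R,16E,18S,19R,20S,21Z) 29-membered ansa-lactam bridging N–C2 and C5 of 6-hydroxy-7-methyl-1,4-naphthoquinone | C/C1=C/C=C\C=C\[C@H](C)[C@H](O)C[C@@H](O)/C(C)=C/C[C@@H](O)/C=C/[C@H](C)[C@@H](O)[C@@H](C)/C=C(/C)C(=O)c2c(O)c(C)cc3c2C(=O)C=C(NC1=O)C3=O | target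

**Step count**
Total: 21 steps. Longest linear sequence: 13 steps (steps 5–13, 15, 19, 20, 21, from Roche ester 10).

**Three steps most likely to fail, with fallbacks**

First, step 21, the new ring-closing quinone C–H amidation. It may fail through low amide nucleophilicity, or through addition at C3 or by oxygen. The fallback is a known macrolactamisation; it sets out from 28 and 32 and rejoins the route at 39. Ester 32 is saponified (LiOH, THF/H2O, 0 °C) to (2Z,4Z)-5-iodo-2-methylpenta-2,4-dienoic acid F1. The hydrostannation/Stille sequence of step 19 is run on 28 using F1 in place of 33 to give the protected seco-acid F2. (NH4)2Ce(NO3)6 followed by aqueous HF, as in step 20, gives the seco-acid quinone F3. NaN3 in AcOH/THF/H2O (conjugate addition of azide and loss of N2, a known quinone amination) gives the 2-aminoquinone seco-acid F4; the same electronic bias directs nitrogen to C2. Macrolactamisation (2-chloro-1-methylpyridinium iodide, Et3N, MeCN/CH2Cl2, 1 mM) then forms the same amide ring bond and gives 39. If the vinylogous amide nitrogen is too unreactive, the quinone is reduced in situ with Na2S2O4 before closure and re-oxidised by air afterwards.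

Second, step 12 (the same concern applies to step 13): the confined-acid acetaldehyde aldol on a large, Lewis-basic enal. The fallback sets out from 21 and rejoins at 22. A Sn(OTf)2/chiral diamine-promoted Mukaiyama aldol (Kobayashi–Mukaiyama; 1-(ethylsulfanyl)-1-(trimethylsilyloxy)ethene, (R)-1-methyl-2-(piperidin-1-ylmethyl)pyrrolidine, Bu3SnF, EtCN, −78 °C) gives, after desilylation on work-up, the β-hydroxy thioester F5. TESOTf/2,6-lutidine gives the silyl ether F6. i-Bu2AlH at −78 °C reduces the thioester to aldehyde 22 (the di-ortho-substituted aryl ketone is inert at this temperature), which then undergoes the Wittig reaction of step 12.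

Third, step 10: addition of the hindered aryllithium to the lactone with in situ silylation. Risks are lactolate silylation, γ-deprotonation and double addition. The fallback sets out from 17 and 9 and rejoins at 20. Lactone 17 is opened with Me(MeO)NH·HCl/Me3Al (THF, 0 °C) to the hydroxy Weinreb amide F7. Silylation (Et3SiCl, imidazole, DMF) gives the silyl ether F8. Aryllithium 18 (from 9, n-BuLi, THF, −78 °C) then adds once, through the stable chelated tetrahedral intermediate, to give ketone 20 directly; the Z geometry is retained and no lactol equilibrium arises.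

**Further compounds**

F1 | step 21 | (2Z,4Z)-5-iodo-2-methylpenta-2,4-dienoic acid | C/C(C(=O)O)=C/C=C\I
F2 | step 21 | (2Z,4Z,6E,8S,9R,11R,12E,15R,16E,18S,19R,20S,21Z)-23-Ar-9-hydroxy-2,8,12,18,20,22-hexamethyl-23-oxo-11,15,19-tris[(triethylsilyl)oxy]tricosa-2,4,6,12,16,21-hexaenoic acid | C/C(C(=O)O)=C/C=C\C=C\[C@H](C)[C@H](O)C[C@@H](O[Si](CC)(CC)CC)/C(C)=C/C[C@@H](O[Si](CC)(CC)CC)/C=C/[C@H](C)[C@@H](O[Si](CC)(CC)CC)[C@@H](C)/C=C(/C)C(=O)c1c(OCc2ccc(OC)cc2)c(C)cc2c(OC)ccc(OC)c12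
F3 | step 21 | (2Z,4Z,6E,8S,9R,11R,12E,15R,16E,18S,19R,20S,21Z)-9,11,15,19-tetrahydroxy-23-(2-hydroxy-3-methyl-5,8-dioxo-5,8-dihydronaphthalen-1-yl)-2,8,12,18,20,22-hexamethyl-23-oxotricosa-2,4,6,12,16,21-hexaenoic acid | C/C(C(=O)O)=C/C=C\C=C\[C@H](C)[C@H](O)C[C@@H](O)/C(C)=C/C[C@@H](O)/C=C/[C@H](C)[C@@H](O)[C@@H](C)/C=C(/C)C(=O)c1c(O)c(C)cc2c1C(=O)C=CC2=O
F4 | step 21 | 6-amino analogue of F3 (aryl = 6-amino-2-hydroxy-3-methyl-5,8-dioxo-5,8-dihydronaphthalen-1-yl) | C/C(C(=O)O)=C/C=C\C=C\[C@H](C)[C@H](O)C[C@@H](O)/C(C)=C/C[C@@H](O)/C=C/[C@H](C)[C@@H](O)[C@@H](C)/C=C(/C)C(=O)c1c(O)c(C)cc2c1C(=O)C=C(N)C2=O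
F5 | step 12 | S-ethyl (3R,4E,6S,7R,8S,9Z)-11-Ar-3-hydroxy-6,8,10-trimethyl-11-oxo-7-[(triethylsilyl)oxy]undeca-4,9-dienethioate | CCSC(=O)C[C@@H](O)/C=C/[C@H](C)[C@@H](O[Si](CC)(CC)CC)[C@@H](C)/C=C(/C)C(=O)c1c(OCc2ccc(OC)cc2)c(C)cc2c(OC)ccc(OC)c12
F6 | step 12 | S-ethyl (3R,4E,6S,7R,8S,9Z)-11-Ar-6,8,10-trimethyl-11-oxo-3,7-bis[(triethylsilyl)oxy]undeca-4,9-dienethioate | CCSC(=O)C[C@@H](O[Si](CC)(CC)CC)/C=C/[C@H](C)[C@@H](O[Si](CC)(CC)CC)[C@@H](C)/C=C(/C)C(=O)c1c(OCc2ccc(OC)cc2)c(C)cc2c(OC)ccc(OC)c12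
F7 | step 10 | (2Z,4S,5R,6S)-5-hydroxy-N-methoxy-N,2,4,6-tetramethylocta-2,7-dienamide | C=C[C@H](C)[C@@H](O)[C@@H](C)/C=C(/C)C(=O)N(C)OC
F8 | step 10 | (2Z,4S,5R,6S)-N-methoxy-N,2,4,6-tetramethyl-5-[(triethylsilyl)oxy]octa-2,7-dienamide | C=C[C@H](C)[C@@H](O[Si](CC)(CC)CC)[C@@H](C)/C=C(/C)C(=O)N(C)OC
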